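**Retrosynthetic overview**

- Feature: in ring A the oxygens on C5 and C8 are para to each other, so ring A is the reduced form of a 2-acyl-5-methoxy-1,4-benzoquinone. Its one unsubstituted carbon next to the acyl group (future C8a) is the β-carbon of both the quinone carbonyl that becomes the C5 oxygen and the C4 ketone.
- Last disconnections: the C8 and C5 O-methyl groups, removed in that order, back to the 5,8-dihydroxy-7-methoxyflavanone.
- Key disconnection O1–C8a: intramolecular oxa-Michael addition of the (S)-carbinol to the acylquinone, followed by re-aromatisation. Ring C is the only ring formed; rings A and B are bought as arenes.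
- C4–C4a comes from an aryllithium (methoxyhydroquinone as its bis-benzyl ether) and a β-hydroxy Weinreb amide. The C2 stereocentre comes from Noyori hydrogenation of a β-keto ester.

Key step: step 7

Remark on the chemistry: 2-methoxyhydroquinone and ethyl 3-(3,4-dimethoxyphenyl)-3-oxopropanoate are assumed purchasable. Ring A is carried as benzyl ethers so that the quinone is released from its hydroquinone by one equivalent of a two-electron oxidant; a one-electron oxidant able to demethylate a trimethoxyaryl ketone, such as (NH4)2Ce(NO3)6, would also attack the 3,4-dimethoxyphenyl carbinol and the cyclised hydroquinone. For the same reason the free phenol is methylated before any Ag2O is used.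

**Route**

Step 1
Reactants: 1 ethyl 3-(3,4-dimethoxyphenyl)-3-oxopropanoate
Product: 2 ethyl (3S)-3-(3,4-dimethoxyphenyl)-3-hydroxypropanoate
Conditions: [RuCl(p-cymene)((R)-BINAP)]Cl (0.5 mol%), H2 (50 bar), EtOH, 50 °C
Reagents that add atoms: none
Why: Noyori asymmetric hydrogenation of a β-keto ester, in which (R)-BINAP directs hydride to the face of the ester-chelated ketone that gives (R)-3-hydroxybutanoates; here that face gives the (S) descriptor because aryl outranks CH2CO2Et, and it sets the only stereocentre of the route.

Step 2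
Reactants: 2 ethyl (3S)-3-(3,4-dimethoxyphenyl)-3-hydroxypropanoate
Product: 3 (3S)-3-(3,4-dimethoxyphenyl)-3-hydroxy-N-methoxy-N-methylpropanamide
Conditions: MeNH(OMe)·HCl (1.6 equiv), i-PrMgCl (4.5 equiv), THF, −20 to 0 °C
Reagents that add atoms: N,O-dimethylhydroxylamine hydrochloride, CNOC.Cl
Why: Weinreb amide formation by aminolysis of the ester with the chloromagnesium amide made in the flask, the free hydroxyl riding through as its magnesium alkoxide, which at this temperature should neither eliminate nor undergo retro-aldol cleavage.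

Step 3
Reactants: 4 2-methoxybenzene-1,4-diol (2-methoxyhydroquinone)
Product: 5 1,4-bis(benzyloxy)-2-methoxybenzene
Conditions: BnBr (2.3 equiv), K2CO3 (3 equiv), degassed DMF, N2, rt
Reagents that add atoms: benzyl bromide, BrCc1ccccc1
Why: Williamson etherification of both phenols, with air excluded so that the electron-rich hydroquinone anion is alkylated before it can be oxidised.

Step 4
Reactants: 5 1,4-bis(benzyloxy)-2-methoxybenzene
Product: 6 1,4-bis(benzyloxy)-2-bromo-5-methoxybenzene (bromine para to the methoxy group)
Conditions: NBS (1.02 equiv), MeCN, 0 °C to rt, dark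
Reagents that add atoms: N-bromosuccinimide, O=C1CCC(=O)N1Br
Why: Electrophilic aromatic bromination at the position para to OMe and ortho to a benzyloxy group, the most activated and least hindered site, as in the bromination of 1,2,4-trimethoxybenzene.

Step 5
Reactants: 6 1,4-bis(benzyloxy)-2-bromo-5-methoxybenzene; 3 (3S)-3-(3,4-dimethoxyphenyl)-3-hydroxy-N-methoxy-N-methylpropanamide
Product: 8 (3S)-1-[2,5-bis(benzyloxy)-4-methoxyphenyl]-3-(3,4-dimethoxyphenyl)-3-hydroxypropan-1-one, via aryllithium 7 (not isolated)
Conditions: 6 (2.3 equiv), n-BuLi (2.25 equiv), THF, −78 °C; then 3 (1.0 equiv), −78 to −40 °C; AcOH in THF at −78 °C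
Reagents that add atoms: n-butyllithium, [Li]CCCC (supplies the lithium of 7 only)
Why: Bromine–lithium exchange followed by Weinreb ketone synthesis, in which one equivalent of 7 deprotonates the hydroxyl and the second adds to the amide to give a chelated tetrahedral intermediate that cannot over-add; the cold acidic quench should release the β-hydroxy ketone before the alkoxide can fragment.

Step 6
Reactants: 8 (3S)-1-[2,5-bis(benzyloxy)-4-methoxyphenyl]-3-(3,4-dimethoxyphenyl)-3-hydroxypropan-1-one
Product: 9 (3S)-1-(2,5-dihydroxy-4-methoxyphenyl)-3-(3,4-dimethoxyphenyl)-3-hydroxypropan-1-one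
Conditions: H2 (1 atm), Pd/C (10 wt% Pd on carbon, 5 mol% Pd), EtOAc, rt, stopped after two equivalents of H2; filtered under argon
Reagents that add atoms: none
Why: Hydrogenolysis of aryl benzyl ethers, which under neutral conditions should be much faster than cleavage of the secondary benzylic C–O bond or reduction of the hydrogen-bonded aryl ketone.

Step 7
Reactants: 9 (3S)-1-(2,5-dihydroxy-4-methoxyphenyl)-3-(3,4-dimethoxyphenyl)-3-hydroxypropan-1-one
Product: 11 (2S)-2-(3,4-dimethoxyphenyl)-5,8-dihydroxy-7-methoxy-2,3-dihydro-4H-chromen-4-one, via acylquinone 10 (not isolated)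
Conditions: PhI(OAc)2 (1.00 equiv, added as a solution), CH2Cl2 (0.02 M), −20 °C, argon; then rt
Reagents that add atoms: none
Why: PhI(OAc)2 takes two electrons and two protons from hydroquinone 9 to give acylquinone 10, whose unsubstituted ring carbon next to the acyl group (future C8a) is β to both the quinone carbonyl that becomes the C5 oxygen and the side-chain C4 ketone; the (S)-carbinol oxygen adds there and the ene-dione adduct enolises to the aromatic 5,8-hydroquinone, which makes the O1–C8a bond irreversible. The closest known reaction type is the conjugate addition of oxygen, nitrogen and sulfur nucleophiles to C3 of 2-acyl-1,4-benzoquinones with re-aromatisation, including the closure of 2-(2-hydroxybenzoyl)benzoquinones to hydroxyxanthones. Ring C closes in a 6-endo-trig mode, as in chalcone-to-flavanone cyclisations. No stereocentre is created, and C2 should keep the (S) configuration of step 1 because none of its bonds is made or broken and the acetic acid released is too weak to ionise the benzylic C–O bond. The step needs attack at C8a only, which the tether secures: addition to the neighbouring quinone carbonyl gives a hemiketal reversibly, and C6 and C7 are out of reach and belong to a deactivated methoxy-enone. Exactly one equivalent of a two-electron oxidant is used so that the more electron-rich product 11 is not carried on to its quinone; any quinone formed by electron exchange with 11 should be drawn back as 10 cyclises, and a Na2S2O4 wash at work-up returns residual quinones to hydroquinones.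

Step 8
Reactants: 11 (2S)-2-(3,4-dimethoxyphenyl)-5,8-dihydroxy-7-methoxy-2,3-dihydro-4H-chromen-4-one
Product: 12 (2S)-2-(3,4-dimethoxyphenyl)-5-hydroxy-7,8-dimethoxy-2,3-dihydro-4H-chromen-4-one
Conditions: TMSCHN2 (1.5 equiv, 2 M in hexanes), i-Pr2NEt (1.0 equiv), MeCN–MeOH 9:1, rt, argon
Reagents that add atoms: (trimethylsilyl)diazomethane, C[Si](C)(C)C=[N+]=[N-]
Why: Diazoalkane O-methylation of a phenol, selective for the free 8-OH because the 5-OH is held in a hydrogen bond to the C4 carbonyl, and run without any oxidant that could take the hydroquinone to a quinone.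

Step 9
Reactants: 12 (2S)-2-(3,4-dimethoxyphenyl)-5-hydroxy-7,8-dimethoxy-2,3-dihydro-4H-chromen-4-one
Product: 13 (2S)-2-(3,4-dimethoxyphenyl)-5,7,8-trimethoxy-2,3-dihydro-4H-chromen-4-one
Conditions: MeI (20 equiv), Ag2O (3 equiv), CH2Cl2, rt, dark
Reagents that add atoms: iodomethane, CI
Why: Purdie-type methylation in which Ag2O activates MeI and takes up HI without a soluble base, so the chelated phenol should be etherified without forming the C3 enolate that would expel the ring oxygen; 12 is no longer a hydroquinone, so Ag2O cannot oxidise ring A.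

**Compound list**

1 | ethyl 3-(3,4-dimethoxyphenyl)-3-oxopropanoate | CCOC(=O)CC(=O)c1ccc(OC)c(OC)c1 | starting material
2 | ethyl (3S)-3-(3,4-dimethoxyphenyl)-3-hydroxypropanoate | COc1ccc([C@@H](O)CC(=O)OCC)cc1OC | intermediate
3 | (3S)-3-(3,4-dimethoxyphenyl)-3-hydroxy-N-methoxy-N-methylpropanamide | COc1ccc([C@@H](O)CC(=O)N(C)OC)cc1OC | intermediate
4 | 2-methoxybenzene-1,4-diol | COc1cc(O)ccc1O | starting material
5 | 1,4-bis(benzyloxy)-2-methoxybenzene | COc1cc(OCc2ccccc2)ccc1OCc1ccccc1 | intermediate
6 | 1,4-bis(benzyloxy)-2-bromo-5-methoxybenzene | COc1cc(OCc2ccccc2)c(Br)cc1OCc1ccccc1 | intermediate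
7 | [2,5-bis(benzyloxy)-4-methoxyphenyl]lithium | COc1cc(OCc2ccccc2)c([Li])cc1OCc1ccccc1 | intermediate
8 | (3S)-1-[2,5-bis(benzyloxy)-4-methoxyphenyl]-3-(3,4-dimethoxyphenyl)-3-hydroxypropan-1-one | COc1ccc([C@@H](O)CC(=O)c2cc(OCc3ccccc3)c(OC)cc2OCc2ccccc2)cc1OC | intermediate
9 | (3S)-1-(2,5-dihydroxy-4-methoxyphenyl)-3-(3,4-dimethoxyphenyl)-3-hydroxypropan-1-one | COc1ccc([C@@H](O)CC(=O)c2cc(O)c(OC)cc2O)cc1OC | intermediate
10 | 2-[(3S)-3-(3,4-dimethoxyphenyl)-3-hydroxypropanoyl]-5-methoxycyclohexa-2,5-diene-1,4-dione | COc1ccc([C@@H](O)CC(=O)C2=CC(=O)C(OC)=CC2=O)cc1OC | intermediate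
11 | (2S)-2-(3,4-dimethoxyphenyl)-5,8-dihydroxy-7-methoxy-2,3-dihydro-4H-chromen-4-one | COc1ccc([C@@H]2CC(=O)c3c(O)cc(OC)c(O)c3O2)cc1OC | intermediate
12 | (2S)-2-(3,4-dimethoxyphenyl)-5-hydroxy-7,8-dimethoxy-2,3-dihydro-4H-chromen-4-one | COc1ccc([C@@H]2CC(=O)c3c(O)cc(OC)c(OC)c3O2)cc1OC | intermediate
13 | (2S)-2-(3,4-dimethoxyphenyl)-5,7,8-trimethoxy-2,3-dihydro-4H-chromen-4-one | COc1ccc([C@@H]2CC(=O)c3c(OC)cc(OC)c(OC)c3O2)cc1OC | target

**Totals**

Total step count: 9. Longest linear sequence: 7 steps (steps 1, 2, 5, 6, 7, 8, 9).

**Steps most likely to fail**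

Step 7. Three processes may go wrong:
- Electron exchange between acylquinone 10 and the more easily oxidised product 11 may over-oxidise the cyclised ring A; the resulting flavanone quinone can tautomerise to a flavone, which destroys C2.
- The β-hydroxy ketone may dehydrate.
- A slow 6-endo closure may let the acylquinone oligomerise.

The fallback closes the ring at the quinone monoketal oxidation level, so that the cyclised product is a phenol monoether and not a hydroquinone. It sets out from 9. The non-chelated 5'-hydroxyl is methylated with TMSCHN2 (i-Pr2NEt, MeCN–MeOH) to give (3S)-3-(3,4-dimethoxyphenyl)-3-hydroxy-1-(2-hydroxy-4,5-dimethoxyphenyl)propan-1-one F1. PhI(OAc)2 in MeOH at 0 °C should oxidise this para-methoxyphenol to 2-[(3S)-3-(3,4-dimethoxyphenyl)-3-hydroxypropanoyl]-4,4,5-trimethoxycyclohexa-2,5-dien-1-one F2. After a change of solvent to CH2Cl2 with catalytic PPTS, the carbinol should add to the same doubly activated carbon, and loss of methanol aromatises ring A. The fallback comes back to the route at 12, and step 8 is then omitted.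

Step 9. Alkylation of the hydrogen-bonded 5-hydroxyl may be sluggish, and prolonged exposure may let β-elimination of the ring oxygen open ring C, with racemisation through the chalcone.

The fallback removes the ketone for the duration of the methylation and sets out from 12:
- NaBH4 (MeOH, 0 °C) reduces the ketone to (2S)-2-(3,4-dimethoxyphenyl)-7,8-dimethoxy-3,4-dihydro-2H-chromene-4,5-diol F3 (mixture of C4 epimers), which has neither the chelate nor an enolisable carbonyl.
- MeI and K2CO3 in acetone at rt methylate the phenol to (2S)-2-(3,4-dimethoxyphenyl)-5,7,8-trimethoxy-3,4-dihydro-2H-chromen-4-ol F4.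
- Dess–Martin oxidation (NaHCO3, CH2Cl2) restores the ketone.

It comes back to the route at 13.

Step 5. The aryllithium may deprotonate the amide at its α-carbon in competition with addition, or the lithium alkoxide may undergo retro-aldol cleavage on warming; either leaves acylation incomplete or erodes the configuration.

The fallback masks the hydroxyl and sets out from 3:
- TBSCl and imidazole in DMF give (3S)-3-[(tert-butyldimethylsilyl)oxy]-3-(3,4-dimethoxyphenyl)-N-methoxy-N-methylpropanamide F5.
- Addition of 7 (1.2 equiv, THF, −78 °C) gives (3S)-1-[2,5-bis(benzyloxy)-4-methoxyphenyl]-3-[(tert-butyldimethylsilyl)oxy]-3-(3,4-dimethoxyphenyl)propan-1-one F6.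
- HF·pyridine in THF at 0 °C removes the silyl group.

It comes back to the route at 8.

**Further compounds**

F1 | step 7 | (3S)-3-(3,4-dimethoxyphenyl)-3-hydroxy-1-(2-hydroxy-4,5-dimethoxyphenyl)propan-1-one | COc1ccc([C@@H](O)CC(=O)c2cc(OC)c(OC)cc2O)cc1OC
F2 | step 7 | 2-[(3S)-3-(3,4-dimethoxyphenyl)-3-hydroxypropanoyl]-4,4,5-trimethoxycyclohexa-2,5-dien-1-one | COc1ccc([C@@H](O)CC(=O)C2=CC(OC)(OC)C(OC)=CC2=O)cc1OC
F3 | step 9 | (2S)-2-(3,4-dimethoxyphenyl)-7,8-dimethoxy-3,4-dihydro-2H-chromene-4,5-diol (C4 epimers) | COc1ccc([C@@H]2CC(O)c3c(O)cc(OC)c(OC)c3O2)cc1OC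
F4 | step 9 | (2S)-2-(3,4-dimethoxyphenyl)-5,7,8-trimethoxy-3,4-dihydro-2H-chromen-4-ol (C4 epimers) | COc1ccc([C@@H]2CC(O)c3c(OC)cc(OC)c(OC)c3O2)cc1OC
F5 | step 5 | (3S)-3-[(tert-butyldimethylsilyl)oxy]-3-(3,4-dimethoxyphenyl)-N-methoxy-N-methylpropanamide | COc1ccc([C@@H](O[Si](C)(C)C(C)(C)C)CC(=O)N(C)OC)cc1OC
F6 | step 5 | (3S)-1-[2,5-bis(benzyloxy)-4-methoxyphenyl]-3-[(tert-butyldimethylsilyl)oxy]-3-(3,4-dimethoxyphenyl)propan-1-one | COc1ccc([C@@H](O[Si](C)(C)C(C)(C)C)CC(=O)c2cc(OCc3ccccc3)c(OC)cc2OCc2ccccc2)cc1OC
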